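The readings were generated by integration for substances that don't exist, and the scatter is random.

Begin at the late end. At 4.00 d the south-west run still holds 6.1% of its electrophile, and the slope of ln(electrophile) over its last two readings is 0.582 d⁻¹, so the curve is still falling and its level lies below that last reading.

the same everywhere: electrophile 0.050 M

| flask | nucleophile | free base | remark | time |
|---|---|---|---|---|
| south-west | 0.075 M | 0.070 M | run made earlier |  |
| west | 0.075 M | 0.27 M | run made earlier |  |
| green | 0.0750 M | 0.0500 M |  | 4.0 d |
| grey | 0.0750 M | 0.100 M |  | 4.0 d |
| blue | 0.0750 M | 0.200 M |  | 4.0 d |

| run | time / d | electrophile / % | target / % |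
|---|---|---|---|
| south-west | 0.333 | 69.8 | 20.0 |
| south-west | 0.500 | 58.4 | 24.8 |
| south-west | 0.833 | 45.3 | 30.4 |
| south-west | 1.04 | 38.8 | 32.8 |
| south-west | 1.67 | 24.0 | 37.3 |
| south-west | 2.50 | 14.6 | 39.2 |
| south-west | 4.00 | 6.1 | 42.6 |
| west | 0.208 | 77.8 | 15.5 |
| west | 0.625 | 51.7 | 28.3 |
| west | 1.04 | 36.2 | 34.1 |
| west | 1.67 | 21.9 | 39.6 |
| west | 2.50 | 12.2 | 40.1 |
| west | 3.00 | 8.7 | 43.2 |
| west | 4.00 | 4.5 | 44.4 |

(standard deviation of a reading: 0.5 percentage points)

- part of the electrophile that has reacted at the end, green
- part of the electrophile that has reacted at the end, grey
- part of the electrophile that has reacted at the end, blue
- what raising the concentration of free base from its lowest to its highest value here does to the part of the electrophile that has reacted (changes below 5 percentage points count as none) (it rises / it falls / no change)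

- what may be going on: electrophile + nucleophile <-> acid set free + target; nucleophile + acid set free <-> protonated nucleophile; acid set free + free base <-> salt of the base; electrophile <-> dormant form; target <-> isomer of the product
- what has gone from electrophile into another species counts as reacted, even if it can come back

Now draw the south-west curve from the start. The first reading gives a log slope of 1.08 d⁻¹, steeper than the tail, so the curve has a knee and then a slower decay. In the south-west run the electrophile stands above the target at 1.04 d and below it at 1.67 d, so they cross between those readings. The south-west target then bends over towards 42.6%. The nucleophile is charged at 1.50 equivalents, which makes the electrophile the limiting reagent. At 4.00 d in the south-west run, 51.3% of the charge is neither electrophile nor target, so what is asked must be read from the electrophile's remainder, not from the target.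

The green, grey and blue flasks share their electrophile, nucleophile and time with the last readings of both runs, and they differ in free base. So carry one number, the base leverage n: the exponent in "remainder, at fixed time and fixed charges of electrophile and nucleophile, proportional to [free base] to the power −n", read as the log of the ratio of the two remainders over the log of the ratio of the two base charges, n = 0.225. It is a rough reading, since each remainder carries a scatter of 0.5 percentage points. Starting from the south-west remainder, I reckon 93.4% reacted in green, a short step below the range of the runs, then 94.4% in grey and 95.2% in blue. That span of 1.8 points is less than the 5 points that counts as a change.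

The forecast says 93%, 94.5% and 95.3%, trend no change, on the ground that “A fourfold rise in base therefore changes little”. For green it stands 0.40 points below my figure.

The flasks give 93.0%, 94.1% and 95.0%, trend no change, a rise of 2 points.

    electrophile + nucleophile ⇌ acid set free + target (K = 7.20, k = 0.570 M⁻¹ h⁻¹)
    nucleophile + acid set free ⇌ protonated nucleophile, settled at all times (K = 99000 M⁻¹)
    acid set free + free base ⇌ salt of the base, settled at all times (K = 56000 M⁻¹)
    electrophile ⇌ dormant form (K = 15.0, k = 0.00950 h⁻¹)
    target ⇌ isomer of the product (K = 0.620, k = 0.0610 h⁻¹)

Moved alone, up or down by one common factor, the settings tried shift the green answer at most as follows: nucleophile (4.2 points), then time (4.2 points), then electrophile (3 points), then free base (0.43 points). Starting from green's remainder of 7.0%, n gives 5.97% for grey, where the flask holds 5.9%, and 5.11% for blue, where the flask holds 5.0%.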